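**Plan**

- Retrosynthesis: the two diphenylmethylene ketals and the C3 O-methyl group come off first. Ring C is then cut at C3–C4, because the 3-oxygenated 4-ketone is an acyloin retron, which leads back to a dialdehyde. The aryl ether bond O1–C2 is cut last, giving a ring-A salicylaldehyde and a ring-B cinnamyl carbonate.
- Forward: ring-A aldehyde 4 (three steps from 3,4,5-trimethoxyphenol) and ring-B carbonate 9 (four steps from 2,3-dihydroxy-4-methoxybenzaldehyde) are joined at O1–C2 by iridium-catalysed branched allylic etherification. Alkene cleavage gives dialdehyde 13, a carbene-catalysed intramolecular benzoin closes ring C, and O-methylation and hydrogenolysis finish.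
- Enabling feature: C4 is a formyl carbon on ring A that a carbene turns into an acyl-anion equivalent, and the second formyl carbon C3 hangs from it through C8a–O1–C2, so a 6-exo attack gives ring C directly as its 3-hydroxy-4-ketone. C2–H, flanked by ring B, O1 and the C3 formyl group, is acidic enough to epimerise, which allows a dynamic kinetic resolution.
- Stereochemistry: C2 is set by the chiral iridium catalyst in step 8 and re-selected in the key step by the chiral carbene. C3 is set in the key step, trans to ring B. Neither centre is touched afterwards.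

Key step: step 10

Assumption: the named antipodes of the phosphoramidite ligand (step 8) and of the triazolium salt (step 10) are taken to give the stated sense of induction and the matched pairing with (R)-13; if the sense proves opposite, the mirror-image catalyst is used. Locants C2, C3, C4, O1 and rings A, B, C follow flavanone numbering throughout.

**Route**

Step 1
Reactants: 1 3,4,5-trimethoxyphenol
Product: 2 6-hydroxy-2,3,4-trimethoxybenzaldehyde
Conditions: MgCl2, Et3N, (CH2O)n, MeCN, reflux; aq. HCl work-up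
Reagents that add atoms: paraformaldehyde (as formaldehyde), C=O
Why: Magnesium-mediated ortho-formylation of a phenol, in which the magnesium phenoxide delivers formaldehyde to the ortho carbon and a second formaldehyde oxidises the benzylic alkoxide by hydride transfer; the two ortho positions of 1 are equivalent, so one product should form.

Step 2
Reactants: 2 6-hydroxy-2,3,4-trimethoxybenzaldehyde
Product: 3 2,3,6-trihydroxy-4-methoxybenzaldehyde
Conditions: BCl3 (4 equiv), CH2Cl2, –78 °C → rt; H2O; product kept under argon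
Reagents that add atoms: none
Why: Lewis-acid ether cleavage, in which BCl3 removes the doubly flanked 3-methoxy group and then, through a cyclic borate, the neighbouring 2-methoxy group ortho to the formyl group, while the planar, conjugated 4-methoxy group para to the aldehyde should stay.

Step 3
Reactants: 3 2,3,6-trihydroxy-4-methoxybenzaldehyde
Product: 4 5-hydroxy-7-methoxy-2,2-diphenyl-1,3-benzodioxole-4-carbaldehyde
Conditions: Ph2CCl2, Ph2O, 170 °C, N2 stream
Reagents that add atoms: dichlorodiphenylmethane, ClC(Cl)(c1ccccc1)c1ccccc1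
Why: Ketalisation of a catechol with a gem-dichloride, in which only the vicinal 2,3-diol can close the five-membered ketal, so the isolated 6-hydroxyl (the future O1) is left free.

Step 4
Reactants: 5 2,3-dihydroxy-4-methoxybenzaldehyde
Product: 6 7-methoxy-2,2-diphenyl-1,3-benzodioxole-4-carbaldehyde
Conditions: Ph2CCl2, Ph2O, 170 °C, N2 stream
Reagents that add atoms: dichlorodiphenylmethane, ClC(Cl)(c1ccccc1)c1ccccc1
Why: The same catechol ketalisation protects the ring-B diol in one operation and ties back the oxygen ortho to the side chain, which lowers hindrance in the later steps.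

Step 5
Reactants: 6 7-methoxy-2,2-diphenyl-1,3-benzodioxole-4-carbaldehyde
Product: 7 ethyl (2E)-3-(7-methoxy-2,2-diphenyl-1,3-benzodioxol-4-yl)prop-2-enoate
Conditions: Ph3P=CHCO2Et, toluene, 90 °C
Reagents that add atoms: ethyl (triphenylphosphoranylidene)acetate, CCOC(=O)C=P(c1ccccc1)(c1ccccc1)c1ccccc1
Why: Wittig olefination with a stabilised ylide, which should give the E-alkene under base-free conditions.

Step 6
Reactants: 7 ethyl (2E)-3-(7-methoxy-2,2-diphenyl-1,3-benzodioxol-4-yl)prop-2-enoate
Product: 8 (2E)-3-(7-methoxy-2,2-diphenyl-1,3-benzodioxol-4-yl)prop-2-en-1-ol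
Conditions: i-Bu2AlH (2.2 equiv), CH2Cl2, –78 °C; Rochelle salt work-up
Reagents that add atoms: none
Why: 1,2-Reduction of an α,β-unsaturated ester to the allylic alcohol by i-Bu2AlH, which leaves the alkene geometry and the ketal untouched.

Step 7
Reactants: 8 (2E)-3-(7-methoxy-2,2-diphenyl-1,3-benzodioxol-4-yl)prop-2-en-1-ol
Product: 9 methyl (2E)-3-(7-methoxy-2,2-diphenyl-1,3-benzodioxol-4-yl)prop-2-en-1-yl carbonate
Conditions: ClCO2Me, pyridine, CH2Cl2, 0 °C
Reagents that add atoms: methyl chloroformate, COC(=O)Cl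
Why: Acylation of the primary alcohol gives the linear allylic carbonate, the standard ionisable substrate for iridium-catalysed allylic substitution.

Step 8
Reactants: 4 5-hydroxy-7-methoxy-2,2-diphenyl-1,3-benzodioxole-4-carbaldehyde; 9 methyl (2E)-3-(7-methoxy-2,2-diphenyl-1,3-benzodioxol-4-yl)prop-2-en-1-yl carbonate
Product: 11 7-methoxy-5-{[(1S)-1-(7-methoxy-2,2-diphenyl-1,3-benzodioxol-4-yl)prop-2-en-1-yl]oxy}-2,2-diphenyl-1,3-benzodioxole-4-carbaldehyde, via sodium aryloxide 10 (not isolated)
Conditions: 4, NaH, THF, 0 °C; then 9, [Ir(cod)Cl]2 (2 mol %), (Sa,Sc,Sc)-O,O′-(1,1′-binaphthyl-2,2′-diyl)-N,N-bis(1-phenylethyl)phosphoramidite (4 mol %, pre-activated with n-PrNH2), THF, 50 °C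
Reagents that add atoms: sodium hydride, [Na+].[H-] (supplies the sodium of 10 only)
Why: Iridium-catalysed asymmetric allylic etherification, in which the cyclometallated iridium–phosphoramidite complex ionises the carbonate to an η3-allyl complex and the aryloxide attacks its aryl-substituted terminus anti to the metal, so that the branched ether forms and C2 is set by catalyst control.

Step 9
Reactants: 11 7-methoxy-5-{[(1S)-1-(7-methoxy-2,2-diphenyl-1,3-benzodioxol-4-yl)prop-2-en-1-yl]oxy}-2,2-diphenyl-1,3-benzodioxole-4-carbaldehyde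
Product: 13 7-methoxy-5-{[(1R)-1-(7-methoxy-2,2-diphenyl-1,3-benzodioxol-4-yl)-2-oxoethyl]oxy}-2,2-diphenyl-1,3-benzodioxole-4-carbaldehyde, via vicinal diol 12 (not isolated)
Conditions: OsO4 (2 mol %), NaIO4 (4 equiv), 2,6-lutidine, dioxane–H2O, rt; crude product dried and used at once
Reagents that add atoms: osmium tetroxide, O=[Os](=O)(=O)=O (oxygen carrier); sodium periodate, [Na+].[O-]I(=O)(=O)=O (terminal oxidant)
Why: Lemieux–Johnson oxidation, in which OsO4 dihydroxylates the only alkene and NaIO4 cleaves the diol and re-oxidises osmium, while 2,6-lutidine suppresses over-oxidation and the aromatic formyl group is inert; the stereocentre keeps its spatial arrangement and only its descriptor changes.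

Step 10
Reactants: 13 7-methoxy-5-{[(1R)-1-(7-methoxy-2,2-diphenyl-1,3-benzodioxol-4-yl)-2-oxoethyl]oxy}-2,2-diphenyl-1,3-benzodioxole-4-carbaldehyde
Product: 14 (2R,3R)-3-hydroxy-7-methoxy-2-(7-methoxy-2,2-diphenyl-1,3-benzodioxol-4-yl)-5,6-(diphenylmethylenedioxy)chroman-4-one
Conditions: (5aR,10bS)-2-(pentafluorophenyl)-5a,10b-dihydro-4H,6H-indeno[2,1-b][1,2,4]triazolo[4,3-d][1,4]oxazin-2-ium tetrafluoroborate (10 mol %), i-Pr2NEt (1 equiv), 4 Å MS, toluene, rt, argon
Reagents that add atoms: none
Why: Proposed new method: the triazolylidene adds to the ring-A formyl group of 13 and proton transfer gives the enaminol, an acyl-anion equivalent at C4 conjugated with ring A, which attacks the aliphatic formyl carbon C3 in a 6-exo-trig closure of ring C; proton shift and loss of the carbene release the α-hydroxy ketone 14. The closest known reaction type is the carbene-catalysed intramolecular crossed benzoin of salicylaldehyde-tethered ketones to 3-hydroxychroman-4-ones, including versions run as a dynamic kinetic resolution of an epimerisable α-stereocentre; an aldehyde acceptor carrying an α-aryloxy stereocentre has not been used, hence the label. C3 is set by the chiral carbene, which exposes one face of the C3 carbonyl in a chair-like transition state with ring B equatorial, so the new hydroxyl should come out trans to ring B, and any 2,3-cis isomer should drift to trans at C3 through the enediol under the amine base. C2 arrives as R from step 8 and is re-selected here, because C2–H (benzylic, α to O1 and to the formyl group) should epimerise through the enol faster than the mismatched (2S)-aldehyde cyclises, so that both enantiomers are funnelled into the (2R,3R) product. The step needs the aromatic aldehyde to be the donor; this is secured by the conjugative stabilisation of its enaminol, by the tied-back dioxole oxygen that keeps this formyl group accessible, and by the α,α-disubstitution of the aliphatic aldehyde, which disfavours carbene addition there and with it the β-elimination of the ring-A aryloxide.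

Step 11
Reactants: 14 (2R,3R)-3-hydroxy-7-methoxy-2-(7-methoxy-2,2-diphenyl-1,3-benzodioxol-4-yl)-5,6-(diphenylmethylenedioxy)chroman-4-one
Product: 15 (2R,3R)-3,7-dimethoxy-2-(7-methoxy-2,2-diphenyl-1,3-benzodioxol-4-yl)-5,6-(diphenylmethylenedioxy)chroman-4-one
Conditions: MeI (excess), Ag2O, 4 Å MS, CH2Cl2, rt, dark
Reagents that add atoms: iodomethane, CI
Why: Silver-oxide-mediated O-methylation of the only free hydroxyl, an α-ketol, under conditions that form no free enolate, so that no bond to C2 or C3 is broken and the trans arrangement should be kept.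

Step 12
Reactants: 15 (2R,3R)-3,7-dimethoxy-2-(7-methoxy-2,2-diphenyl-1,3-benzodioxol-4-yl)-5,6-(diphenylmethylenedioxy)chroman-4-one
Product: 16 (2R,3R)-2-(2,3-dihydroxy-4-methoxyphenyl)-5,6-dihydroxy-3,7-dimethoxychroman-4-one
Conditions: H2 (1 atm), Pd/C (10 %), THF–MeOH, rt; work-up under argon
Reagents that add atoms: none
Why: Hydrogenolysis of the doubly benzylic C–O bonds of both diphenylmethylene ketals frees the two catechols as diphenylmethane is lost, while the C2–O1 bond, the C4 carbonyl and the three methyl ethers should survive and neither stereocentre is involved.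

**Compound list**

1 | 3,4,5-trimethoxyphenol | COc1cc(O)cc(OC)c1OC | starting material
2 | 6-hydroxy-2,3,4-trimethoxybenzaldehyde | O=Cc1c(O)cc(OC)c(OC)c1OC | intermediate
3 | 2,3,6-trihydroxy-4-methoxybenzaldehyde | O=Cc1c(O)cc(OC)c(O)c1O | intermediate
4 | 5-hydroxy-7-methoxy-2,2-diphenyl-1,3-benzodioxole-4-carbaldehyde | O=Cc1c(O)cc(OC)c2OC(c3ccccc3)(c3ccccc3)Oc12 | intermediate
5 | 2,3-dihydroxy-4-methoxybenzaldehyde | COc1ccc(C=O)c(O)c1O | starting material
6 | 7-methoxy-2,2-diphenyl-1,3-benzodioxole-4-carbaldehyde | COc1ccc(C=O)c2OC(c3ccccc3)(c3ccccc3)Oc12 | intermediate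
7 | ethyl (2E)-3-(7-methoxy-2,2-diphenyl-1,3-benzodioxol-4-yl)prop-2-enoate | CCOC(=O)/C=C/c1ccc(OC)c2OC(c3ccccc3)(c3ccccc3)Oc12 | intermediate
8 | (2E)-3-(7-methoxy-2,2-diphenyl-1,3-benzodioxol-4-yl)prop-2-en-1-ol | OC/C=C/c1ccc(OC)c2OC(c3ccccc3)(c3ccccc3)Oc12 | intermediate
9 | methyl (2E)-3-(7-methoxy-2,2-diphenyl-1,3-benzodioxol-4-yl)prop-2-en-1-yl carbonate | COC(=O)OC/C=C/c1ccc(OC)c2OC(c3ccccc3)(c3ccccc3)Oc12 | intermediate
10 | sodium 4-formyl-7-methoxy-2,2-diphenyl-1,3-benzodioxol-5-olate (not isolated) | [Na+].[O-]c1cc(OC)c2OC(c3ccccc3)(c3ccccc3)Oc2c1C=O | intermediate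
11 | 7-methoxy-5-{[(1S)-1-(7-methoxy-2,2-diphenyl-1,3-benzodioxol-4-yl)prop-2-en-1-yl]oxy}-2,2-diphenyl-1,3-benzodioxole-4-carbaldehyde | COc1ccc([C@H](C=C)Oc2cc(OC)c3OC(c4ccccc4)(c4ccccc4)Oc3c2C=O)c2OC(c3ccccc3)(c3ccccc3)Oc12 | intermediate
12 | 5-{[(1R)-2,3-dihydroxy-1-(7-methoxy-2,2-diphenyl-1,3-benzodioxol-4-yl)propyl]oxy}-7-methoxy-2,2-diphenyl-1,3-benzodioxole-4-carbaldehyde, both epimers at the new carbinol carbon (not isolated) | COc1ccc([C@H](C(O)CO)Oc2cc(OC)c3OC(c4ccccc4)(c4ccccc4)Oc3c2C=O)c2OC(c3ccccc3)(c3ccccc3)Oc12 | intermediate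
13 | 7-methoxy-5-{[(1R)-1-(7-methoxy-2,2-diphenyl-1,3-benzodioxol-4-yl)-2-oxoethyl]oxy}-2,2-diphenyl-1,3-benzodioxole-4-carbaldehyde | COc1ccc([C@H](C=O)Oc2cc(OC)c3OC(c4ccccc4)(c4ccccc4)Oc3c2C=O)c2OC(c3ccccc3)(c3ccccc3)Oc12 | intermediate
14 | (2R,3R)-3-hydroxy-7-methoxy-2-(7-methoxy-2,2-diphenyl-1,3-benzodioxol-4-yl)-5,6-(diphenylmethylenedioxy)chroman-4-one | COc1ccc([C@H]2Oc3cc(OC)c4OC(c5ccccc5)(c5ccccc5)Oc4c3C(=O)[C@@H]2O)c2OC(c3ccccc3)(c3ccccc3)Oc12 | intermediate
15 | (2R,3R)-3,7-dimethoxy-2-(7-methoxy-2,2-diphenyl-1,3-benzodioxol-4-yl)-5,6-(diphenylmethylenedioxy)chroman-4-one | COc1ccc([C@H]2Oc3cc(OC)c4OC(c5ccccc5)(c5ccccc5)Oc4c3C(=O)[C@@H]2OC)c2OC(c3ccccc3)(c3ccccc3)Oc12 | intermediate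
16 | (2R,3R)-2-(2,3-dihydroxy-4-methoxyphenyl)-5,6-dihydroxy-3,7-dimethoxychroman-4-one | COc1ccc([C@H]2Oc3cc(OC)c(O)c(O)c3C(=O)[C@@H]2OC)c(O)c1O | target

**Count and risks**

Total step count: 12. Longest linear sequence: 9 steps (5 to 16, steps 4 to 12).

Steps most likely to fail:

1. Step 10 (labelled step). What may go wrong: the carbene may add to the aliphatic aldehyde, which would lead to β-elimination of the ring-A aryloxide or to a benzoin in the inverse sense; the dynamic kinetic resolution may be incomplete; the C2 enol may undergo a base-induced aldol addition onto the ring-A formyl group. The fallback uses known chemistry only and avoids the labile dialdehyde; it sets out from 11 and comes back at 14. Wittig methylenation of the ring-A formyl group (Ph3PCH3Br, KOt-Bu, THF, 0 °C) should give the diene 4-ethenyl-7-methoxy-5-{[(1S)-1-(7-methoxy-2,2-diphenyl-1,3-benzodioxol-4-yl)prop-2-en-1-yl]oxy}-2,2-diphenyl-1,3-benzodioxole F1. Ring-closing metathesis with the second-generation Grubbs catalyst (H2IMes)(PCy3)Cl2Ru=CHPh in CH2Cl2 at 40 °C should close ring C at C3=C4 and give (2S)-7-methoxy-2-(7-methoxy-2,2-diphenyl-1,3-benzodioxol-4-yl)-5,6-(diphenylmethylenedioxy)-2H-chromene F2. Dihydroxylation with OsO4 (cat.) and N-methylmorpholine N-oxide in acetone–H2O, from the face anti to ring B, should give (2R,3S,4S)-7-methoxy-2-(7-methoxy-2,2-diphenyl-1,3-benzodioxol-4-yl)-5,6-(diphenylmethylenedioxy)chromane-3,4-diol F3. Activated MnO2 in CH2Cl2 should oxidise only the benzylic C4 carbinol and give 14, after which steps 11 and 12 follow unchanged.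

2. Step 8. What may go wrong: the hindered, chelating ortho-formyl aryloxide may erode the branched regioselectivity or the enantioselectivity, and the catalyst may re-ionise the product ether. The fallback sets out from 8 (with 4) and comes back at 13. Sharpless asymmetric epoxidation of 8 (Ti(Oi-Pr)4, L-(+)-diethyl tartrate, t-BuOOH, 4 Å MS, CH2Cl2, –20 °C) should give [(2S,3S)-3-(7-methoxy-2,2-diphenyl-1,3-benzodioxol-4-yl)oxiran-2-yl]methanol F4. Opening with phenol 4 mediated by Ti(Oi-Pr)4 in CH2Cl2, at the benzylic carbon with inversion, should give 5-{[(1R,2S)-2,3-dihydroxy-1-(7-methoxy-2,2-diphenyl-1,3-benzodioxol-4-yl)propyl]oxy}-7-methoxy-2,2-diphenyl-1,3-benzodioxole-4-carbaldehyde F5. Cleavage of the diol with NaIO4 in THF–H2O at 0 °C should give 13 directly, so that step 9 is bypassed as well.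

3. Step 12. What may go wrong: the ketals may hydrogenolyse slowly, with competing reduction of the C4 carbonyl or cleavage of the benzylic C2–O1 bond, and the freed catechols may oxidise in air. The fallback sets out from 15 and comes back at 16. It replaces reductive by hydrolytic cleavage: AcOH–H2O at 80 °C under argon should hydrolyse both ketals to the catechols and benzophenone. No new compound is formed (F0).

**Further compounds**

F1 | step 10 | 4-ethenyl-7-methoxy-5-{[(1S)-1-(7-methoxy-2,2-diphenyl-1,3-benzodioxol-4-yl)prop-2-en-1-yl]oxy}-2,2-diphenyl-1,3-benzodioxole | COc1ccc([C@H](C=C)Oc2cc(OC)c3OC(c4ccccc4)(c4ccccc4)Oc3c2C=C)c2OC(c3ccccc3)(c3ccccc3)Oc12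
F2 | step 10 | (2S)-7-methoxy-2-(7-methoxy-2,2-diphenyl-1,3-benzodioxol-4-yl)-5,6-(diphenylmethylenedioxy)-2H-chromene | COc1ccc([C@H]2Oc3cc(OC)c4OC(c5ccccc5)(c5ccccc5)Oc4c3C=C2)c2OC(c3ccccc3)(c3ccccc3)Oc12
F3 | step 10 | (2R,3S,4S)-7-methoxy-2-(7-methoxy-2,2-diphenyl-1,3-benzodioxol-4-yl)-5,6-(diphenylmethylenedioxy)chromane-3,4-diol | COc1ccc([C@H]2Oc3cc(OC)c4OC(c5ccccc5)(c5ccccc5)Oc4c3[C@H](O)[C@@H]2O)c2OC(c3ccccc3)(c3ccccc3)Oc12
F4 | step 8 | [(2S,3S)-3-(7-methoxy-2,2-diphenyl-1,3-benzodioxol-4-yl)oxiran-2-yl]methanol | OC[C@@H]1O[C@H]1c1ccc(OC)c2OC(c3ccccc3)(c3ccccc3)Oc12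
F5 | step 8 | 5-{[(1R,2S)-2,3-dihydroxy-1-(7-methoxy-2,2-diphenyl-1,3-benzodioxol-4-yl)propyl]oxy}-7-methoxy-2,2-diphenyl-1,3-benzodioxole-4-carbaldehyde | COc1ccc([C@H]([C@@H](O)CO)Oc2cc(OC)c3OC(c4ccccc4)(c4ccccc4)Oc3c2C=O)c2OC(c3ccccc3)(c3ccccc3)Oc12
F0 | step 12 | none | none
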